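Readings and results are calculated with constants of no real substance; scatter was added.

2.00 equivalents is what theta starts with. I call this the nucleophile in hand: the lesser of the free base and protonated nucleophile charges, as a fraction of the electrophile charged, because I take proton transfer as instant and one base frees one nucleophile.

| setting | grey | amber | gamma | theta | eta |
|---|---|---|---|---|---|
| electrophile | 0.14 M | 0.14 M | 0.14 M | 0.14 M | 0.14 M |
| free base | 0.20 M | 0.93 M | 1.10 M | 0.280 M | 0.560 M |
| protonated nucleophile | 0.35 M | 0.35 M | 0.350 M | 0.350 M | 0.350 M |
| protic impurity | 0.028 M | 0.028 M | 0.0280 M | 0.0280 M | 0.0280 M |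
| remark | run made earlier | run made earlier |  |  |  |
| time |  |  | 5.0 h | 5.0 h | 5.0 h |

| run | time / h | electrophile / % | target / % |
|---|---|---|---|
| grey | 0.167 | 94 | 5 |
| grey | 0.500 | 88 | 11 |
| grey | 0.833 | 79 | 13 |
| grey | 1.33 | 69 | 24 |
| grey | 2.00 | 61 | 31 |
| grey | 2.50 | 58 | 32 |
| amber | 0.200 | 90 | 8 |
| amber | 0.333 | 84 | 17 |
| amber | 0.500 | 79 | 18 |
| amber | 0.833 | 71 | 28 |
| amber | 1.50 | 53 | 42 |
| amber | 2.50 | 33 | 54 |

(readings scatter by 1.5 percentage points)

1. part of the electrophile that has reacted at the end, gamma
2. part of the electrophile that has reacted at the end, theta
3. part of the electrophile that has reacted at the end, eta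
4. what raising the concentration of free base from its lowest to its highest value here does to the part of the electrophile that has reacted (changes below 5 percentage points count as none) (no change / it falls / it rises)

- the numbers in the tables scatter with a standard deviation of 1.5 percentage points
- a reading or a percentage of target counts all its forms, free or not

The amber run starts with 2.50 in hand and keeps 33 % of its electrophile at 2.50 h. I read that as a pseudo-first-order constant of 0.443 h⁻¹, or 0.177 h⁻¹ per equivalent in hand. The grey run has 1.43 in hand, so I expect 0.253 h⁻¹, and its single reading at 0.500 h gives 0.256 h⁻¹.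

Theta therefore starts near 0.354 h⁻¹ and slows. Each target costs one equivalent in hand, but theta has less free base than protonated nucleophile, so I reckon that its acid takes back a second. Eta has more base than protonated nucleophile and electrophile together, so I reckon on one per target there. Please leave theta's base charge as it is.

The forecast gives 88 % for gamma, 70 % for theta and 83 % for eta, and says of raising the base: it rises. It holds that “the free nucleophile therefore falls about twice as fast as the electrophile”.

    electrophile + protic impurity → quenched substrate (k = 8.46 × 10⁻⁴ L mol⁻¹ s⁻¹)
    nucleophile + acid set free ⇌ protonated nucleophile, settled at all times (K = 230 L mol⁻¹)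
    electrophile + nucleophile → acid set free + target (k = 3.48 × 10⁻⁴ L mol⁻¹ s⁻¹)
    acid set free + free base ⇌ salt of the base, settled at all times (K = 4300 L mol⁻¹)
    crystals ⇌ target, rate k5*(cs5 - [target]) while solid is left; crystals form when [target] > cs5 (solubility = 35.0 mM, k = 0.00726 s⁻¹)

At 5.0 h gamma has reacted 85.7 %, theta 70.9 % and eta 83.8 %, and on raising the base from theta's charge to gamma's the flask's answer is: it rises, by 15 percentage points. Theta then has 3.8 % of its free base left, less than its 29 % of electrophile. Its 2.00 in hand, less two per target at 57.4 %, gives 0.852 equivalents, and the flask holds 0.818. Gamma's neighbour with 0.087 M of protonated nucleophile starts with 0.621 in hand, and one per target at 29.0 % leaves 0.332. It holds 0.329 equivalents and has reacted 44.7 %.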